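**Assumption:** the SMILES carries no stereodescriptors and neither biaryl axis is configurationally stable at room temperature (no doubly ortho-flanked axis), so the target is treated as one achiral constitution and no stereocentre has to be set.

## Retrosynthetic overview

1. Target ⇒ acid-triggered, redox-neutral dehydrative aromatisation of a β-hydroxy ketone (aldol adduct). This last step creates the aromatic ring of terminal naphthol A and aromatises central ring B.
2. Aldol adduct ⇒ key intermolecular aldol addition of the lithium enolate of a 4-aryl-8-methoxy-1-tetralone (rings B + C) to the carbonyl of 4,4,5-trimethoxynaphthalen-1(4H)-one, forming the B(C2)–A(C1) bond.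
3. 4-Aryl tetralone ⇒ Suzuki coupling of an enol triflate (ring B precursor, ketone masked as dimethyl ketal) with a 1-naphthylboronate (ring C), then C=C hydrogenation and ketal hydrolysis, forming the B(C4)–C(C1) bond.
4. Quinone monoketal and enol triflate ⇐ 5-methoxy-1-naphthol (para oxidative ketalisation); boronate ⇐ 8-methoxy-1-naphthol (para bromination, MOM protection, borylation).
5. Ring order: all carbocycles are bought as naphthalenes; ring C stays aromatic, ring B is carried as a tetralone, and rings A and B are aromatised together in the final step.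

## Route

Step 1
Reactants: 1 5-methoxynaphthalen-1-ol
Product: 2 4,4,5-trimethoxynaphthalen-1(4H)-one
Conditions: PhI(OAc)2 (2.2 equiv), MeOH, 0 → 23 °C
Reagents that add atoms: methanol (CO)
Why: Hypervalent-iodine oxidative dearomatisation (Pelter-type para-oxidation) oxidises the 1-naphthol twice at its free para position in methanol, first to the 4-methoxy naphthol and then to the 4,4-dimethyl ketal; no stereocentre is formed.

Step 2
Reactants: 2 4,4,5-trimethoxynaphthalen-1(4H)-one
Product: 3 4,4,5-trimethoxy-3,4-dihydronaphthalen-1(2H)-one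
Conditions: H2 (1 atm), 5% Pd/C, K2CO3 (cat.), EtOAc, 23 °C, stopped after 1 equiv H2
Reagents that add atoms: none
Why: Catalytic hydrogenation of the disubstituted enone C=C is much faster than reduction of the aryl ketone or arene, and the trace of base prevents acid-triggered loss of methanol and aromatisation.

Step 3
Reactants: 3 4,4,5-trimethoxy-3,4-dihydronaphthalen-1(2H)-one
Product: 4 4,4,5-trimethoxy-3,4-dihydronaphthalen-1-yl trifluoromethanesulfonate
Conditions: KN(SiMe3)2, THF, −78 °C; PhNTf2, −78 → 0 °C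
Reagents that add atoms: N-phenylbis(trifluoromethanesulfonimide) (O=S(=O)(N(c1ccccc1)S(=O)(=O)C(F)(F)F)C(F)(F)F)
Why: Kinetic enolate formation at the only α-CH2 followed by O-sulfonylation (enol triflate synthesis) proceeds under cold basic conditions that leave the ketal intact.

Step 4
Reactants: 5 8-methoxynaphthalen-1-ol
Product: 6 4-bromo-8-methoxynaphthalen-1-ol
Conditions: NBS (1.0 equiv), MeCN, −20 → 0 °C
Reagents that add atoms: N-bromosuccinimide (BrN1C(=O)CCC1=O)
Why: Electrophilic aromatic bromination goes para to the free hydroxyl, the most activated position of a 1-naphthol, and NBS in MeCN is para-selective.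

Step 5
Reactants: 6 4-bromo-8-methoxynaphthalen-1-ol
Product: 7 1-bromo-5-methoxy-4-(methoxymethoxy)naphthalene
Conditions: NaH, DMF, 0 °C; MOMCl, 0 → 23 °C
Reagents that add atoms: chloromethyl methyl ether (COCCl)
Why: Williamson-type O-alkylation of the sodium naphthoxide installs a MOM acetal that survives the basic, reductive and enolate steps ahead and leaves in the final acid step.

Step 6
Reactants: 7 1-bromo-5-methoxy-4-(methoxymethoxy)naphthalene
Product: 8 2-[5-methoxy-4-(methoxymethoxy)naphthalen-1-yl]-4,4,5,5-tetramethyl-1,3,2-dioxaborolane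
Conditions: B2pin2, Pd(dppf)Cl2 (3 mol%), KOAc, 1,4-dioxane, 90 °C
Reagents that add atoms: bis(pinacolato)diboron (CC1(C)OB(OC1(C)C)B1OC(C)(C)C(C)(C)O1)
Why: Miyaura borylation of the aryl bromide, with the weak acetate base preventing onward Suzuki homocoupling.

Step 7
Reactants: 4 4,4,5-trimethoxy-3,4-dihydronaphthalen-1-yl trifluoromethanesulfonate; 8 2-[5-methoxy-4-(methoxymethoxy)naphthalen-1-yl]-4,4,5,5-tetramethyl-1,3,2-dioxaborolane
Product: 9 4-[5-methoxy-4-(methoxymethoxy)naphthalen-1-yl]-1,1,8-trimethoxy-1,2-dihydronaphthalene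
Conditions: Pd(dppf)Cl2 (5 mol%), K3PO4, 1,4-dioxane/H2O (10:1), 70 °C
Reagents that add atoms: none
Why: Suzuki–Miyaura cross-coupling of an enol triflate with an arylboronate runs in a basic medium that the dimethyl ketal and MOM ether tolerate, and forms the bond between ring B (C4) and ring C (C1).

Step 8
Reactants: 9 4-[5-methoxy-4-(methoxymethoxy)naphthalen-1-yl]-1,1,8-trimethoxy-1,2-dihydronaphthalene
Product: 11 8-methoxy-4-[5-methoxy-4-(methoxymethoxy)naphthalen-1-yl]-3,4-dihydronaphthalen-1(2H)-one (racemic), via saturated dimethyl ketal 10 (not isolated)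
Conditions: H2 (3 atm), 10% Pd/C, K2CO3 (cat.), EtOAc, 23 °C; filter; then PPTS, acetone/H2O (10:1), 23 °C
Reagents that add atoms: water (O)
Why: Heterogeneous hydrogenation reduces the trisubstituted styrene-type C=C (base suppresses benzylic C–O hydrogenolysis) and mild acid then hydrolyses the benzylic dimethyl ketal, which is far more labile than the aryl MOM ether; the new C4 stereocentre is racemic and is erased when ring B aromatises.

Step 9
Reactants: 11 8-methoxy-4-[5-methoxy-4-(methoxymethoxy)naphthalen-1-yl]-3,4-dihydronaphthalen-1(2H)-one; 2 4,4,5-trimethoxynaphthalen-1(4H)-one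
Product: 12 2-(1-hydroxy-4,4,5-trimethoxy-1,4-dihydronaphthalen-1-yl)-8-methoxy-4-[5-methoxy-4-(methoxymethoxy)naphthalen-1-yl]-3,4-dihydronaphthalen-1(2H)-one (mixture of diastereomers, used crude)
Conditions: LiN(iPr)2 (1.1 equiv), THF, −78 °C; then 2 (1.3 equiv), −78 °C; AcOH, −78 °C
Reagents that add atoms: none
Why: Crossed aldol addition in which the kinetic lithium enolate at C2 adds 1,2 to the dienone carbonyl of the quinone monoketal (1,4-attack is hindered by the adjacent quaternary ketal carbon) and a cold acidic quench prevents retro-aldol; the three stereocentres form as a mixture that is erased in step 10.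

Step 10
Reactants: 12 2-(1-hydroxy-4,4,5-trimethoxy-1,4-dihydronaphthalen-1-yl)-8-methoxy-4-[5-methoxy-4-(methoxymethoxy)naphthalen-1-yl]-3,4-dihydronaphthalen-1(2H)-one
Product: 16 2,4-bis(4-hydroxy-5-methoxynaphthalen-1-yl)-8-methoxynaphthalen-1-ol, via p-quinol 13 (not isolated), via quinone methide 14 (not isolated), via MOM-protected ternaphthol 15 (not isolated)
Conditions: TsOH·H2O (3 equiv), THF/H2O (5:1), 23 °C then 60 °C; then MeOH, 60 °C; Ar
Reagents that add atoms: water (O)
Why: Acid hydrolyses the dienone ketal to the p-quinol, the β-hydroxy ketone dehydrates through its enol (aldol-condensation-type elimination) to a p-quinone methide whose prototropic shifts aromatise ring A and ring B at unchanged overall oxidation level, and acidic methanolysis finally removes the MOM ether; no stereocentre remains.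

## Compound list

1 | 5-methoxynaphthalen-1-ol | COc1cccc2c(O)cccc12 | starting material
2 | 4,4,5-trimethoxynaphthalen-1(4H)-one | O=C1C=CC(OC)(OC)c2c(OC)cccc12 | intermediate
3 | 4,4,5-trimethoxy-3,4-dihydronaphthalen-1(2H)-one | O=C1CCC(OC)(OC)c2c(OC)cccc12 | intermediate
4 | 4,4,5-trimethoxy-3,4-dihydronaphthalen-1-yl trifluoromethanesulfonate | O=S(=O)(OC1=CCC(OC)(OC)c2c(OC)cccc12)C(F)(F)F | intermediate
5 | 8-methoxynaphthalen-1-ol | COc1cccc2cccc(O)c12 | starting material
6 | 4-bromo-8-methoxynaphthalen-1-ol | COc1cccc2c(Br)ccc(O)c12 | intermediate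
7 | 1-bromo-5-methoxy-4-(methoxymethoxy)naphthalene | COCOc1ccc(Br)c2cccc(OC)c12 | intermediate
8 | 2-[5-methoxy-4-(methoxymethoxy)naphthalen-1-yl]-4,4,5,5-tetramethyl-1,3,2-dioxaborolane | COCOc1ccc(B2OC(C)(C)C(C)(C)O2)c2cccc(OC)c12 | intermediate
9 | 4-[5-methoxy-4-(methoxymethoxy)naphthalen-1-yl]-1,1,8-trimethoxy-1,2-dihydronaphthalene | COCOc1ccc(C2=CCC(OC)(OC)c3c(OC)cccc23)c2cccc(OC)c12 | intermediate
10 | 4-[5-methoxy-4-(methoxymethoxy)naphthalen-1-yl]-1,1,8-trimethoxy-1,2,3,4-tetrahydronaphthalene (racemic) | COCOc1ccc(C2CCC(OC)(OC)c3c(OC)cccc23)c2cccc(OC)c12 | intermediate (not isolated)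
11 | 8-methoxy-4-[5-methoxy-4-(methoxymethoxy)naphthalen-1-yl]-3,4-dihydronaphthalen-1(2H)-one (racemic) | COCOc1ccc(C2CCC(=O)c3c(OC)cccc23)c2cccc(OC)c12 | intermediate
12 | 2-(1-hydroxy-4,4,5-trimethoxy-1,4-dihydronaphthalen-1-yl)-8-methoxy-4-[5-methoxy-4-(methoxymethoxy)naphthalen-1-yl]-3,4-dihydronaphthalen-1(2H)-one (diastereomer mixture) | COCOc1ccc(C2CC(C3(O)C=CC(OC)(OC)c4c(OC)cccc34)C(=O)c3c(OC)cccc23)c2cccc(OC)c12 | intermediate
13 | 2-(1-hydroxy-5-methoxy-4-oxo-1,4-dihydronaphthalen-1-yl)-8-methoxy-4-[5-methoxy-4-(methoxymethoxy)naphthalen-1-yl]-3,4-dihydronaphthalen-1(2H)-one (diastereomer mixture) | COCOc1ccc(C2CC(C3(O)C=CC(=O)c4c(OC)cccc34)C(=O)c3c(OC)cccc23)c2cccc(OC)c12 | intermediate (not isolated)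
14 | 8-methoxy-2-(5-methoxy-4-oxonaphthalen-1(4H)-ylidene)-4-[5-methoxy-4-(methoxymethoxy)naphthalen-1-yl]-3,4-dihydronaphthalen-1(2H)-one (alkene isomer mixture) | COCOc1ccc(C2CC(=C3C=CC(=O)c4c(OC)cccc34)C(=O)c3c(OC)cccc23)c2cccc(OC)c12 | intermediate (not isolated)
15 | 2-(4-hydroxy-5-methoxynaphthalen-1-yl)-8-methoxy-4-[5-methoxy-4-(methoxymethoxy)naphthalen-1-yl]naphthalen-1-ol | COCOc1ccc(-c2cc(-c3ccc(O)c4c(OC)cccc34)c(O)c3c(OC)cccc23)c2cccc(OC)c12 | intermediate (not isolated)
16 | 2,4-bis(4-hydroxy-5-methoxynaphthalen-1-yl)-8-methoxynaphthalen-1-ol | COc1cccc2c(-c3cc(-c4ccc(O)c5c(OC)cccc45)c4cccc(OC)c4c3O)ccc(O)c12 | target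

## Step count and risks

Total steps: 10. Longest linear sequence: 7 steps (1 → 2 → 3 → 4 → 9 → 11 → 12 → 16; the branch from 5 is equally long).

The route as a whole is designed on paper and has not been run. The three steps most likely to fail:

**Step 9 (key aldol).** A ketone enolate adding to a hindered dienone carbonyl can revert (retro-aldol) or drift to the 1,4-adduct. The fallback sets out from tetralone 11. LiN(iPr)2 and Me3SiCl (THF, −78 °C) convert it into trimethyl({8-methoxy-4-[5-methoxy-4-(methoxymethoxy)naphthalen-1-yl]-3,4-dihydronaphthalen-1-yl}oxy)silane F1. A fluoride-catalysed Mukaiyama-type aldol with 2 (Bu4N[Ph3SiF2] 5 mol%, THF, −78 → −40 °C) then traps the aldolate by silyl transfer as 8-methoxy-4-[5-methoxy-4-(methoxymethoxy)naphthalen-1-yl]-2-{4,4,5-trimethoxy-1-[(trimethylsilyl)oxy]-1,4-dihydronaphthalen-1-yl}-3,4-dihydronaphthalen-1(2H)-one F2, so the addition cannot revert. F2 goes into the aqueous acid of step 10, which removes the silyl group together with the ketal, and the route is rejoined at p-quinol 13.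

**Step 10 (dehydrative aromatisation cascade).** Acid-induced retro-aldol or a dienone–phenol-type 1,2-shift of the quinol may compete with dehydration. The fallback sets out from aldol adduct 12 and replaces the redox-neutral isomerisation by a reduction–oxidation pair. PPTS in acetone/H2O at 23 °C gives p-quinol 13, this time isolated. Zn dust in AcOH/THF at 23 °C removes the tertiary hydroxyl reductively and aromatises ring A, giving 2-(4-hydroxy-5-methoxynaphthalen-1-yl)-8-methoxy-4-[5-methoxy-4-(methoxymethoxy)naphthalen-1-yl]-3,4-dihydronaphthalen-1(2H)-one F3. Aerobic dehydrogenation of the tetralone ring (Pd(O2CCF3)2, 2-(dimethylamino)pyridine, TsOH, O2, DMSO, 80 °C) brings the route back at 15, from which the last stage of step 10 gives 16.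

**Step 7 (Suzuki coupling).** Enol triflate 4 aromatises easily by loss of methanol, and the electron-rich boronate 8 can protodeboronate. The fallback sets out from bromide 7 and ketone 3 and makes the same bond by carbonyl addition. n-BuLi (THF, −78 °C) gives [5-methoxy-4-(methoxymethoxy)naphthalen-1-yl]lithium F4, which adds to 3 to give 1-[5-methoxy-4-(methoxymethoxy)naphthalen-1-yl]-4,4,5-trimethoxy-1,2,3,4-tetrahydronaphthalen-1-ol F5. Burgess reagent (THF, 50 °C) dehydrates the tertiary alcohol under neutral conditions that keep the ketal, returning at 9; steps 3 and 6 are then not needed.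

## Further compounds

F1 | step 9 | trimethyl({8-methoxy-4-[5-methoxy-4-(methoxymethoxy)naphthalen-1-yl]-3,4-dihydronaphthalen-1-yl}oxy)silane | COCOc1ccc(C2CC=C(O[Si](C)(C)C)c3c(OC)cccc23)c2cccc(OC)c12
F2 | step 9 | 8-methoxy-4-[5-methoxy-4-(methoxymethoxy)naphthalen-1-yl]-2-{4,4,5-trimethoxy-1-[(trimethylsilyl)oxy]-1,4-dihydronaphthalen-1-yl}-3,4-dihydronaphthalen-1(2H)-one | COCOc1ccc(C2CC(C3(O[Si](C)(C)C)C=CC(OC)(OC)c4c(OC)cccc34)C(=O)c3c(OC)cccc23)c2cccc(OC)c12
F3 | step 10 | 2-(4-hydroxy-5-methoxynaphthalen-1-yl)-8-methoxy-4-[5-methoxy-4-(methoxymethoxy)naphthalen-1-yl]-3,4-dihydronaphthalen-1(2H)-one | COCOc1ccc(C2CC(c3ccc(O)c4c(OC)cccc34)C(=O)c3c(OC)cccc23)c2cccc(OC)c12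
F4 | step 7 | [5-methoxy-4-(methoxymethoxy)naphthalen-1-yl]lithium | [Li]c1ccc(OCOC)c2c(OC)cccc12
F5 | step 7 | 1-[5-methoxy-4-(methoxymethoxy)naphthalen-1-yl]-4,4,5-trimethoxy-1,2,3,4-tetrahydronaphthalen-1-ol | COCOc1ccc(C2(O)CCC(OC)(OC)c3c(OC)cccc23)c2cccc(OC)c12
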